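(The numbers in the tables stem from a simulated flask on assumed constants; the scatter is artificial.)

Which flask holds more target after 6.0 h, the cold north-east or the warmer north, and how much?

in all of them: starting material 0.25 M; catalyst 0.5 mol%

| flask | added ligand | temperature | remark | time |
|---|---|---|---|---|
| theta | 1.8 mM | 0 °C | run made earlier |  |
| north-east | 1.2 mM | 0 °C |  | 6.0 h |
| north | 1.2 mM | 20 °C |  | 6.0 h |

- theta (time / min: target / %, starting material / %): 8.00: 7.6, 93.2; 15.0: 13.4, 86.7; 30.0: 23.2, 78.3; 60.0: 34.2, 64.9; 120: 46.1, 54.2

(standard deviation of a reading: 1 percentage point)

- the flask that comes out highest in amount of target, in percent of the starting material charged, or "all alike" when all lie within 1.5 percentage points (north-east / north / all alike)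
- target at the end, in percent of the starting material charged, north-east
- target at the end, in percent of the starting material charged, north

- amounts and yields of target count crystals too
- given per volume of solution although it is solid: crystals
- the analysis behind the earlier runs scatters by 1 percentage point, standard deviation
- on the list of suspects stand: isomer of the product A + catalyst <-> isomer of the product B + catalyst; crystals <-> target; catalyst + added ligand <-> idle complex; starting material + catalyst <-> target + catalyst; target + catalyst <-> isomer of the product A + catalyst
- the earlier runs do not show what temperature does; that part of a forecast is a guess
- no earlier run changes the charge of added ligand; that part of a forecast is a guess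

I began with the main step alone, starting material going reversibly to target. Its rate follows free catalyst, which I took as steady within a run, so the approach to the plateau is pseudo-first-order. In equal time steps such an approach shrinks by a constant factor. Theta's starting material fell by 35.1% in its first 60.0 min, then by 11 percentage points in the next 60.0 min, a factor of 0.305. That gave the relaxation half-life of the main step, the time in which the distance to the plateau halves, as 35.0 min. The same factor put the plateau near 49.5% starting material and 50.5% target. North-east's 6.0 h held 10.3 such half-lives, so its answer was a plateau, not a speed.

Then I added the drain to the isomers. Theta's last two readings summed to 100%, within the scatter of 1 point, so I took off only a little. Crystals I did not add: theta's last target reading, 46.1%, lay below that plateau, so it gave no sign of them. Last came the ligand, 1.2 mM against theta's 1.8 mM, with catalyst charged at 1.25 mM. I guessed that less ligand frees more catalyst, which shortens the half-life and leaves the plateau alone. My number for north-east was just under 50.5%. Warming should also shorten the half-life, so north too would be a plateau flask, at a height theta cannot show.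

The forecast read a higher plateau from the same run, near 53% target. It gave 52% for north-east and 42% for north, with north-east highest, noting “The equilibrium shift is unknown”.

North-east gave 47.2% and north 28.6%, so north-east came out highest, but north lay well below 42%.

    isomer of the product A + catalyst ⇌ isomer of the product B + catalyst, rate k1*[catalyst]*[isomer of the product A] forward; the back reaction follows from the equilibrium constant (K = 0.240, k = 0.240 /M/s, Ea = 48.0 kJ/mol, ΔH = −44.0 kJ/mol)
    crystals ⇌ target, rate k2*(cs2 - [target]) while solid is left; crystals form when [target] > cs2 (solubility = 0.180 M, k = 0.0190 /s)
    catalyst + added ligand ⇌ idle complex, settled at all times (K = 400 /M, ΔH = 0 kJ/mol)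
    starting material + catalyst ⇌ target + catalyst, rate k4*[starting material]*[catalyst] forward; the back reaction follows from the equilibrium constant (K = 1.00, k = 0.200 /M/s, Ea = 46.0 kJ/mol, ΔH = −25.0 kJ/mol)
    target + catalyst ⇌ isomer of the product A + catalyst, rate k5*[catalyst]*[target] forward; the back reaction follows from the equilibrium constant (K = 0.370, k = 0.00650 /M/s, Ea = 66.0 kJ/mol, ΔH = 1.00 kJ/mol)
    (constants at 0 °C)

In north the main step's relaxation half-life at the end, 0.0837 h, was shorter than the 35.0 min read from theta, and that of target with isomer of the product A, 1.22 h, was still short against 6.0 h, and target stood nearly flat, reading 29.3% at 3.00 h and 28.6% at 6.00 h, a level lower than the plateau read from theta. Counted with 35.0 min, north-east had 5.14 half-lives behind it by 3.00 h, and its starting material moved after that from 50.1% to 47.9%.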